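The ash run lost more free monomer than it put into chains: by 80.0 s, 58.1% of the charge had gone and 19.5% stood in chains. The difference, 38.6%, nears the protic impurity charge of 40.0%, so the impurity reads as taking free monomer one for one.

| setting | ash | flask |
|---|---|---|
| free monomer | 0.10 M | 0.10 M |
| protic impurity | 0.040 M | 0.0200 M |
| pre-initiator | 2 mol% | 2 mol% |
| remark | run made earlier |  |
| time |  | 4.0 min |

- ash (time / s: monomer in chains / %, free monomer / %): 15.0: 0, 73.8; 30.0: 3.8, 62.9; 40.0: 6.6, 57.2; 60.0: 13.6, 48.9; 80.0: 19.5, 41.9

(standard deviation of a reading: 1 percentage point)

- whether the average number of monomer units in a chain (chains begun, living or dead) reaches 20 by 4.0 min (no / yes)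
- average number of monomer units in a chain (chains begun, living or dead) at 4.0 min

- the average divides the monomer in chains by the number of chains begun, living and dead together
- what was read earlier has a scatter of 1 percentage point, one standard deviation
- candidate steps: free monomer + initiator -> living end + monomer in chains; free monomer + living end -> monomer in chains + living end; protic impurity + free monomer -> quenched substrate; monomer in chains + living end -> free monomer + living end; pre-initiator -> initiator
- the earlier runs do not show the number of chains; that part of a forecast is a guess
- no earlier run changes the charge of protic impurity; that part of a forecast is a guess

My own reckoning brackets the flask between two estimates. The upper edge is the ceiling length, 40.0 units: the free monomer charged less the protic impurity, over the pre-initiator charged, one chain for each pre-initiator charged. The chain count is a guess, since no run shows it, so this edge is an estimate and not a bound.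

For the lower edge, the last interval of the ash run reads as a pseudo-first-order growth constant of 0.00650 s⁻¹. Held flat, started at 30.0 s and run to 4.0 min on the free monomer that the impurity leaves in the flask, it reckons 59.6% in chains. On the same guessed chain count that gives an estimated length of 29.8, above the wanted 20.

The forecast says yes and 30, at the lower edge of this bracket, and warns: “The chain count, possible depropagation and any impurity effect on the lag are guesses”.

The flask gives yes and 32.8, inside the bracket and below the ceiling length of 40.0.

    free monomer + initiator → living end + monomer in chains (k = 2.30 L mol⁻¹ s⁻¹)
    free monomer + living end → monomer in chains + living end, rate k2*[living end]*[free monomer] (k = 7.60 L mol⁻¹ s⁻¹)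
    protic impurity + free monomer → quenched substrate (k = 0.800 L mol⁻¹ s⁻¹)
    monomer in chains + living end → free monomer + living end, rate k4*[living end] as long as [monomer in chains] is above zero (k = 0.0900 s⁻¹)
    pre-initiator → initiator (k = 0.0160 s⁻¹)

At 4.00 min the flask makes monomer in chains 1.41 times faster than it uses it up, each step taken net, against 3.56 times at 1.80 min, and 16.6% free monomer stands beside 63.4% in chains. At 40.0 min the flask still holds 11.8% free monomer, with 68.2% in chains and a length of 34.1.

The runs stem from a simulated flask for an exercise, noise included.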